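**Conventions.** Lignan locants are used throughout: C7/C7' are the benzylic carbons, C8/C8' the carbons joined in the middle, C9/C9' the oxygenated methylenes. ArA is the 3-methoxyphenyl ring on C7 whose para oxygen ends as the free phenol. ArB is the 3-methoxyphenyl ring on C7' whose para oxygen ends as the prenyl ether. Ring A is O–C7–C8–C8'–C9' and ring B is O–C7'–C8'–C8–C9.

## Analysis of the target

Compound 16 is a furofuran lignan: two tetrahydrofuran rings, ring A and ring B, are cis-fused through the shared C8–C8' bond, with ArA on C7 and ArB on C7'. The four stereocentres are contiguous and have the configuration (7R,7'R,8S,8'S). H8 and H8' are cis, and each aryl group lies on the convex face (H7/H8 and H7'/H8' trans), so the core is C2-symmetric and belongs to the series antipodal to (+)-pinoresinol. The two halves differ only in the substituent on the para oxygen, so the two aryl ends have to be distinguished by protecting groups from the outset. The sensitive sites are the two benzylic C–O bonds (ionisation and epimerisation under acid), the free phenol and the electron-rich rings (oxidation), and the prenyl aryl ether. The prenyl ether does not tolerate acid, hydrogenation, zerovalent palladium, one-electron oxidants or heat (aromatic Claisen rearrangement) and is best installed late. The main difficulty is absolute control of C8 and C8' in a skeleton that carries no carbonyl group to direct it. The plan rests on one feature: C8–C8' joins two C6–C3 units with the skeleton and oxygenation of ferulic acid, and both benzylic carbons C7 and C7' carry electron-rich rings and end up bonded to oxygen. A C7–C7' bond can therefore be made temporarily, inside a cyclobutane C7–C7'–C8'–C8, and cut later by oxidation while the oxygens on C9' and C9 close onto C7 and C7'.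

## Retrosynthetic reasoning

**Endgame, 16 back to 12.** The phenol of ArA is unmasked last, so 16 comes from silyl ether 15. The prenyl ether C–O bond of 15 is cut to phenol 13 and bromide 14. Phenol 13 comes from allyl ether 12, in which an allyl group holds the place of the prenyl group. The prenyl group is kept out of the earlier steps because the radical cation of an aryl prenyl ether would lose a stabilised allylic cation in the oxidative step. The allyl and silyl groups are removed by mechanistically unrelated reactions, so the two phenols can be addressed one after the other.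

**Furofuran to cyclobutane, 12 back to 11.** Both benzylic C–O bonds (O–C7 and O–C7') are cut and C7 is joined to C7', which gives cyclobutane diol 11. This is the only disconnection that removes both rings and both benzylic stereocentres at once while leaving C8 and C8' untouched. The trans arrangement of the two hydroxymethyl groups in 11 corresponds to the cis ring fusion of 12 once each oxygen closes onto the benzylic carbon of the other half. The forward reaction has to break the doubly benzylic, strained C7–C7' bond by oxidation and deliver each aryl group to the convex face.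

**Diol to dilactone, 11 back to 10.** C9 and C9' are raised to the ester level, so that 11 comes from dilactone 10 by hydride reduction. This turns the two halves into acceptor-substituted alkenes in the next retrosynthetic step and lets the chiral diol 7 act as a recoverable tether.

**Cyclobutane to two cinnamates, 10 back to 9.** The bonds C8–C8' and C7–C7' are cut together in a [2+2] sense, giving diester 9. Every skeletal carbon of the target then comes from two cinnamic acids. The forward reaction has to give the head-to-head adduct, the trans relationship at C8/C8' and one absolute sense, all of which are asked of the short C2-symmetric tether. The configuration at C7/C7' is irrelevant.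

**Tether assembly, 9 back to 3, 6 and 7.** The two ester C–O bonds are cut in turn: 9 comes from mono-ester 8 and acid 6, and 8 from acid 3 and diol 7. The two hydroxyls of 7 are homotopic, so the order of acylation raises no regiochemical question.

**Acids, 3 and 6 back to 1.** Both acids come from 1 by O-silylation or by O-allylation with 4, so the only difference between the halves is introduced in the first two steps.

## Alternatives that were turned down

**Alternative 1:** Ring A is disconnected to a cyclopropane fused onto a preformed ring B, the oxabicyclohexane ester A1, in which C7 is bonded to both C8 and C8'. In the forward key step a benzylic sulfur ylide carrying ArA would add to C8 of an enantiopure ring-B dihydrofuran ester, anti to ArB, and the ester enolate would close onto C7. A later donor–acceptor ring expansion (Cloke–Wilson type) would cut C7–C8' and bring the C9' oxygen onto C7. In its favour, all reaction types are polar and well understood, C8 is relayed from C7' through a rigid bicycle, and C7 need not be controlled because it ionises in the expansion. Against it, ring B must first be made as a single enantiomer by separate chemistry. The ylide has to form a quaternary cyclopropane carbon on a trisubstituted acceptor. The expansion works poorly at the ester oxidation level and would need redox adjustments, and the ester protecting group on ArB still has to be exchanged for prenyl. It is the safer plan step by step but clearly longer. The chosen plan offers instead both halves from one acid, a recoverable chirality source and fewer operations.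

**Alternative 2:** The bonds C7–C8 and C7'–C8' are disconnected from a four-carbon butenolide core. In the forward key step a lithiated aryl dithiane (acyl-anion equivalent for ArA–C7) would add to C8 of a butenolide bearing a menthyl acetal auxiliary, anti to the acetal, and the enolate would be trapped at C8' by the ArB aldehyde to give lactone A2. Unmasking, global reduction and acid closure would finish the furofuran. In its favour, this is a convergent three-component union whose trans C8/C8' relationship and absolute sense follow reliably from the auxiliary, and the prenyl ether could be carried on the aldehyde from the start. On reliability it is the stronger plan, and its step count is comparable. Against it for this target, it needs a stoichiometric auxiliary from the less accessible menthyl series, cryogenic organolithium chemistry, and a dithiane cleavage (thiophilic metal salts or oxidants) next to electron-rich rings and a prenyl alkene. It also ends in an acid-mediated closure that the prenyl aryl ether tolerates poorly. The chosen plan avoids these reagents and takes all carbons from one feedstock acid, at the price of a less certain ring-forming step.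

**Alternative 3:** The C8–C8' bond is made by a 1,2-shift. Ring A in ester A3 would arise by Wolff ring contraction of a six-membered diazo ketone, itself from a hetero-Diels–Alder reaction of the ArA aldehyde. Photolysis in an alcohol would expel N2, C8 would migrate to the carbene carbon C8', and the ketene would be trapped as the ester at C7'. ArB would then be added to that ester carbon, followed by reduction and closure of ring B. In its favour, C7 can be set by a catalytic asymmetric cycloaddition, ring A is secured early, and the aryl groups are varied freely, which is stronger than the chosen plan for analogue work. Against it, the sequence is long and linear (cycloaddition, installation of C9, diazo transfer, contraction, then four or more steps to ring B). C8' emerges unselectively and must be corrected by equilibration, and three protecting groups are needed. The chosen plan is shorter and more convergent, although its late steps are less precedented.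

Key step: step 5

Remark: tether 7 is used as whichever enantiomer favours the (8S,8'S) cyclobutane. One calibration run settles the choice.

## Route

Step 1
Reactants: 1 (E)-ferulic acid
Product: 3 (E)-3-[3-methoxy-4-(triisopropylsilyloxy)phenyl]prop-2-enoic acid, via the bis-silylated silyl ester 2 (not isolated)
Conditions: TIPSCl (2.3 equiv), imidazole (5 equiv), DMF, 23 °C; then K2CO3, THF–H2O, 0 °C; HCl to pH 3
Reagents that add atoms: triisopropylsilyl chloride, CC(C)[Si](Cl)(C(C)C)C(C)C
Why: Silylation of both the phenol and the acid, then selective hydrolysis of the much more labile silyl ester, should leave the hindered aryl silyl ether in place.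

Step 2
Reactants: 1 (E)-ferulic acid; 4 allyl bromide
Product: 6 (E)-3-[4-(allyloxy)-3-methoxyphenyl]prop-2-enoic acid, via the allyl ester 5 (not isolated)
Conditions: 4 (2.4 equiv), K2CO3, DMF, 50 °C; then 2 M NaOH, MeOH, 50 °C; HCl to pH 2
Reagents that add atoms: allyl bromide (4), C=CCBr; sodium hydroxide, [Na+].[OH-]
Why: Williamson alkylation of phenoxide and carboxylate is followed by saponification of the allyl ester, which leaves the aryl allyl ether untouched.

Step 3
Reactants: 3 (E)-3-[3-methoxy-4-(triisopropylsilyloxy)phenyl]prop-2-enoic acid; 7 trans-2,2-dimethyl-1,3-dioxolane-4,5-dimethanol as a single enantiomer, the one that gives (8S,8'S) in step 5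
Product: 8 [trans-5-(hydroxymethyl)-2,2-dimethyl-1,3-dioxolan-4-yl]methyl (E)-3-[3-methoxy-4-(triisopropylsilyloxy)phenyl]prop-2-enoate
Conditions: 7 (3 equiv), DCC, DMAP (10 mol %), CH2Cl2, 0 to 23 °C
Reagents that add atoms: none
Why: Steglich esterification with the diol in excess should favour mono-acylation; the two hydroxyls are homotopic, so only one mono-ester exists and surplus 7 is recovered.

Step 4
Reactants: 8 the mono-ester; 6 (E)-3-[4-(allyloxy)-3-methoxyphenyl]prop-2-enoic acid
Product: 9 {trans-5-[({(E)-3-[4-(allyloxy)-3-methoxyphenyl]prop-2-enoyl}oxy)methyl]-2,2-dimethyl-1,3-dioxolan-4-yl}methyl (E)-3-[3-methoxy-4-(triisopropylsilyloxy)phenyl]prop-2-enoate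
Conditions: DCC, DMAP (10 mol %), CH2Cl2, 0 to 23 °C
Reagents that add atoms: none
Why: A second Steglich esterification acylates the remaining primary hydroxyl; the acetonide, the silyl ether and both alkenes are inert to the carbodiimide.

Step 5
Reactants: 9 the mixed diester
Product: 10 the ten-membered cyclic diester formed between both hydroxyls of 7 and (1S,2S,3R,4R)-3-[4-(allyloxy)-3-methoxyphenyl]-4-[3-methoxy-4-(triisopropylsilyloxy)phenyl]cyclobutane-1,2-dicarboxylic acid (all four ring substituents mutually trans; lignan descriptors 7R,7'R,8S,8'S)
Conditions: [Ir(dF(CF3)ppy)2(dtbbpy)]PF6 (1 mol %), 450 nm LEDs, degassed MeCN (2 mM), 25 °C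
Reagents that add atoms: none
Why: Triplet energy transfer from the excited iridium complex to either cinnamate gives a twisted alkene triplet whose C8 adds to C8' of the tethered partner; this first bond closes the ten-membered dilactone in 10-exo-trig fashion and leaves benzylic radicals at C7 and C7', which after spin inversion recombine to close the cyclobutane (collapse of a 1,4-biradical, the second bond of a stepwise [2+2]). The closest known reaction types are the energy-transfer dimerisation of cinnamate esters to head-to-head, all-trans cyclobutanes and the photodimerisation of dicinnamates templated by a diol. C8 and C8' are created in the first bond formation: the C2 axis of the dioxolane makes the reacting faces of the two α-carbons equivalent, so they combine in like fashion and the two carbonyl-bearing carbons end up trans, while the chosen enantiomer of the tether selects the pair that gives (8S,8'S). C7 and C7' are set when the relaxed biradical closes, each aryl taking the side away from its neighbours, but their configuration is of no consequence because this bond is cut in step 7. Head-to-head regiochemistry follows from the short tether joining the two carboxyl ends and from the preference for the doubly benzylic biradical, and high dilution secures the intramolecular course. E/Z isomerisation of the cinnamates is harmless, since both isomers are re-excited, the product no longer accepts triplet energy, and the face of C8 that reacts does not depend on alkene geometry.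

Step 6
Reactants: 10 the cyclobutane dilactone
Product: 11 {(1S,2S,3R,4R)-3-[4-(allyloxy)-3-methoxyphenyl]-4-[3-methoxy-4-(triisopropylsilyloxy)phenyl]cyclobutane-1,2-diyl}dimethanol
Conditions: LiAlH4, THF, 0 °C; H2O, 15% NaOH work-up
Reagents that add atoms: none
Why: Hydride reduction of both lactone carbonyls gives the two primary alcohols and releases tether 7 for recovery; C8 and C8' are not enolised under these conditions, and the aryl silyl ether and allyl ether should be inert at 0 °C.

Step 7
Reactants: 11 the cyclobutane diol
Product: 12 (1R,3aS,4R,6aS)-1-[3-methoxy-4-(triisopropylsilyloxy)phenyl]-4-[4-(allyloxy)-3-methoxyphenyl]tetrahydro-1H,3H-furo[3,4-c]furan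
Conditions: graphite anode, Pt cathode, undivided cell, constant current (2.2 F/mol), (4-BrC6H4)3N (10 mol %), 2,6-lutidine, LiClO4, MeCN–CH2Cl2 (4:1), 0 °C
Reagents that add atoms: none
Why: Proposed new method: one-electron oxidation of a dialkoxyaryl ring by the anodically generated aminium radical cation should trigger cleavage of the strained, doubly benzylic C7–C7' bond to a 1,4-radical cation; the benzylic cation is captured 5-exo-trig by the hydroxymethyl oxygen on the carbon across the former ring (O on C9' onto C7), and the remaining benzylic radical is oxidised and captured the same way (O on C9 onto C7'), with lutidine carrying the protons to the cathode. Each aryl group should settle on the convex face, as in the closure of 8–8'-linked bis(quinone methides) to pinoresinol, while C8 and C8' are untouched; the closest known reaction types are the nucleophile-trapped ring opening of arylcyclopropane radical cations and the cycloreversion of 1,2-diarylcyclobutane radical cations.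

Step 8
Reactants: 12 the allyl-protected furofuran
Product: 13 2-methoxy-4-{(1R,3aS,4R,6aS)-4-[3-methoxy-4-(triisopropylsilyloxy)phenyl]tetrahydro-1H,3H-furo[3,4-c]furan-1-yl}phenol
Conditions: Pd(PPh3)4 (5 mol %), morpholine, THF, 23 °C
Reagents that add atoms: none
Why: Zerovalent palladium ionises the aryl allyl ether to a π-allyl complex that morpholine intercepts (Tsuji–Trost deallylation); the benzylic ethers of the furofuran are not allylic and the silyl ether is inert to the amine.

Step 9
Reactants: 13 the mono-phenol; 14 prenyl bromide
Product: 15 (1R,3aS,4R,6aS)-1-[3-methoxy-4-(triisopropylsilyloxy)phenyl]-4-{3-methoxy-4-[(3-methylbut-2-en-1-yl)oxy]phenyl}tetrahydro-1H,3H-furo[3,4-c]furan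
Conditions: 14, K2CO3, acetone, 40 °C
Reagents that add atoms: prenyl bromide (14), CC(C)=CCBr
Why: Williamson O-alkylation of the only free phenoxide at the primary allylic carbon of 14; the mild base in acetone should leave the hindered aryl silyl ether and the benzylic stereocentres untouched.

Step 10
Reactants: 15 the silyl ether
Product: 16 2-methoxy-4-[(1R,3aS,4R,6aS)-4-{3-methoxy-4-[(3-methylbut-2-en-1-yl)oxy]phenyl}tetrahydro-1H,3H-furo[3,4-c]furan-1-yl]phenol
Conditions: Bu4NF, AcOH (1:1), THF, 0 °C
Reagents that add atoms: none
Why: Fluoride cleaves the aryl O–Si bond; buffering with acetic acid keeps the medium near neutral, so neither the prenyl ether nor the benzylic C–O bonds are disturbed.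

## Compound list

1 | (E)-ferulic acid, (E)-3-(4-hydroxy-3-methoxyphenyl)prop-2-enoic acid | COc1cc(/C=C/C(=O)O)ccc1O | starting material
2 | triisopropylsilyl (E)-3-[3-methoxy-4-(triisopropylsilyloxy)phenyl]prop-2-enoate | COc1cc(/C=C/C(=O)O[Si](C(C)C)(C(C)C)C(C)C)ccc1O[Si](C(C)C)(C(C)C)C(C)C | intermediate
3 | (E)-3-[3-methoxy-4-(triisopropylsilyloxy)phenyl]prop-2-enoic acid | COc1cc(/C=C/C(=O)O)ccc1O[Si](C(C)C)(C(C)C)C(C)C | intermediate
4 | allyl bromide (3-bromoprop-1-ene) | C=CCBr | starting material
5 | allyl (E)-3-[4-(allyloxy)-3-methoxyphenyl]prop-2-enoate | COc1cc(/C=C/C(=O)OCC=C)ccc1OCC=C | intermediate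
6 | (E)-3-[4-(allyloxy)-3-methoxyphenyl]prop-2-enoic acid | COc1cc(/C=C/C(=O)O)ccc1OCC=C | intermediate
7 | trans-2,2-dimethyl-1,3-dioxolane-4,5-dimethanol (2,3-O-isopropylidenethreitol, single enantiomer; the structures do not show the hand of this diol, free or bound) | CC1(C)OC(CO)C(CO)O1 | starting material
8 | [trans-5-(hydroxymethyl)-2,2-dimethyl-1,3-dioxolan-4-yl]methyl (E)-3-[3-methoxy-4-(triisopropylsilyloxy)phenyl]prop-2-enoate | COc1cc(ccc1O[Si](C(C)C)(C(C)C)C(C)C)/C=C/C(=O)OCC1OC(C)(C)OC1CO | intermediate
9 | {trans-5-[({(E)-3-[4-(allyloxy)-3-methoxyphenyl]prop-2-enoyl}oxy)methyl]-2,2-dimethyl-1,3-dioxolan-4-yl}methyl (E)-3-[3-methoxy-4-(triisopropylsilyloxy)phenyl]prop-2-enoate | COc1cc(ccc1O[Si](C(C)C)(C(C)C)C(C)C)/C=C/C(=O)OCC1OC(C)(C)OC1COC(=O)/C=C/c1ccc(OCC=C)c(OC)c1 | intermediate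
10 | ten-membered cyclic diester of (1S,2S,3R,4R)-3-[4-(allyloxy)-3-methoxyphenyl]-4-[3-methoxy-4-(triisopropylsilyloxy)phenyl]cyclobutane-1,2-dicarboxylic acid with both hydroxyls of 7 (all-trans cyclobutane) | COc1cc(ccc1O[Si](C(C)C)(C(C)C)C(C)C)[C@@H]1[C@@H](c4ccc(OCC=C)c(OC)c4)[C@@H]2C(=O)OCC3OC(C)(C)OC3COC(=O)[C@@H]12 | intermediate
11 | {(1S,2S,3R,4R)-3-[4-(allyloxy)-3-methoxyphenyl]-4-[3-methoxy-4-(triisopropylsilyloxy)phenyl]cyclobutane-1,2-diyl}dimethanol | COc1cc(ccc1O[Si](C(C)C)(C(C)C)C(C)C)[C@@H]1[C@@H](c2ccc(OCC=C)c(OC)c2)[C@H](CO)[C@H]1CO | intermediate
12 | (1R,3aS,4R,6aS)-1-[3-methoxy-4-(triisopropylsilyloxy)phenyl]-4-[4-(allyloxy)-3-methoxyphenyl]tetrahydro-1H,3H-furo[3,4-c]furan | COc1cc([C@@H]2OC[C@@H]3[C@H]2CO[C@H]3c2ccc(OCC=C)c(OC)c2)ccc1O[Si](C(C)C)(C(C)C)C(C)C | intermediate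
13 | 2-methoxy-4-{(1R,3aS,4R,6aS)-4-[3-methoxy-4-(triisopropylsilyloxy)phenyl]tetrahydro-1H,3H-furo[3,4-c]furan-1-yl}phenol | COc1cc([C@@H]2OC[C@@H]3[C@H]2CO[C@H]3c2ccc(O)c(OC)c2)ccc1O[Si](C(C)C)(C(C)C)C(C)C | intermediate
14 | prenyl bromide (1-bromo-3-methylbut-2-ene) | CC(C)=CCBr | starting material
15 | (1R,3aS,4R,6aS)-1-[3-methoxy-4-(triisopropylsilyloxy)phenyl]-4-{3-methoxy-4-[(3-methylbut-2-en-1-yl)oxy]phenyl}tetrahydro-1H,3H-furo[3,4-c]furan | COc1cc([C@@H]2OC[C@@H]3[C@H]2CO[C@H]3c2ccc(OCC=C(C)C)c(OC)c2)ccc1O[Si](C(C)C)(C(C)C)C(C)C | intermediate
16 | 2-methoxy-4-[(1R,3aS,4R,6aS)-4-{3-methoxy-4-[(3-methylbut-2-en-1-yl)oxy]phenyl}tetrahydro-1H,3H-furo[3,4-c]furan-1-yl]phenol | COc1cc([C@@H]2OC[C@@H]3[C@H]2CO[C@H]3c2ccc(OCC=C(C)C)c(OC)c2)ccc1O | target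

## Step count and least certain steps

Total: 10 steps. Longest linear sequence: 9 steps (steps 1, 3, 4, 5, 6, 7, 8, 9, 10 from 1); step 2 is the side branch.

**Step 7 (proposed new method).** The most likely failure is fragmentation of the opened 1,4-radical cation along C8–C8' (complete cycloreversion to two cinnamyl alcohol units) before the hydroxyl closes onto the benzylic cation. Over-oxidation of the product, whose rings are as electron-rich as those of the substrate, and incomplete convex-face selectivity at C7/C7' are further risks.
Fallback with known chemistry, setting out from 11 and returning at 12: both hydroxyls would be acetylated (Ac2O, pyridine) to the diacetate F1. Photoinduced electron-transfer oxygenation (9,10-dicyanoanthracene, O2, visible light, MeCN) is an established way of turning strained 1,2-diarylcycloalkanes into cyclic peroxides. It should insert O2 into the C7–C7' bond and give the 1,2-dioxane F2 as a mixture of benzylic epimers. LiAlH4 would cleave the O–O bond and both acetates to the tetraol F3. Acid-catalysed double cyclodehydration (camphorsulfonic acid, CH2Cl2) is the classical closure of such 1,4-diaryl-2,3-bis(hydroxymethyl)butane-1,4-diols through benzylic cations, and would give 12.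

**Step 5 (key step).** Closure of the ten-membered ring may be slow relative to decay of the alkene triplet, so that E/Z cycling and, on long irradiation, intermolecular oligomerisation take over. The flexible tether may also discriminate the faces of C8/C8' poorly. These failures need a different approach.
Fallback, setting out from 3 and returning at 16: it gives up the tether and uses the C2 symmetry of the core. Acid 3 would be converted into its methyl ester F4 (MeOH, DCC, DMAP). Intermolecular energy-transfer dimerisation under the same sensitiser, which favours the head-to-head all-trans adduct, would give the racemic diester F5. LiAlH4 reduction and separation of the enantiomers on a chiral stationary phase would give the diol F6. The conditions of step 7 would convert it into the bis-silyl ether F7, and Bu4NF would release (−)-pinoresinol F8. Mono-alkylation with one equivalent of 14 (K2CO3, acetone) can give only one mono-ether, 16, because the two phenols are homotopic; unreacted F8 would be recycled.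

**Step 3.** Mono-acylation of a symmetrical diol is statistical, so bis-acylation may consume acid 3 even with excess 7.
Fallback, setting out from 7 and returning at 9: mono-silylation (NaH, TBSCl, THF) would give the mono-silyl ether F9. Esterification with 6 (DCC, DMAP) would give the ester F10, and Bu4NF/AcOH would free the hydroxyl to give the mono-ester F11. Acyl migration in F11 is degenerate because of the symmetry of the diol. Esterification with 3 would then give 9. The silyl-protected acid is introduced last, so no fluoride step follows it.

**Step 9.** Carbonate may slowly cleave the aryl silyl ether, which would lead to double prenylation, and some C-alkylation of the phenoxide is possible.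
Fallback, setting out from 13 and returning at 15: base-free Mitsunobu etherification of 13 with 3-methylbut-2-en-1-ol (PPh3, diisopropyl azodicarboxylate, THF) would activate the alcohol instead of generating a phenoxide and would make no new intermediate.

## Further compounds

F1 | step 7 | {(1S,2S,3R,4R)-3-[4-(allyloxy)-3-methoxyphenyl]-4-[3-methoxy-4-(triisopropylsilyloxy)phenyl]cyclobutane-1,2-diyl}bis(methylene) diacetate | COc1cc(ccc1O[Si](C(C)C)(C(C)C)C(C)C)[C@@H]1[C@@H](c2ccc(OCC=C)c(OC)c2)[C@H](COC(C)=O)[C@H]1COC(C)=O
F2 | step 7 | {(4S,5S)-6-[4-(allyloxy)-3-methoxyphenyl]-3-[3-methoxy-4-(triisopropylsilyloxy)phenyl]-1,2-dioxane-4,5-diyl}bis(methylene) diacetate (C3 and C6 epimer mixture) | COc1cc(ccc1O[Si](C(C)C)(C(C)C)C(C)C)C1OOC(c2ccc(OCC=C)c(OC)c2)[C@H](COC(C)=O)[C@H]1COC(C)=O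
F3 | step 7 | (2S,3S)-4-[4-(allyloxy)-3-methoxyphenyl]-2,3-bis(hydroxymethyl)-1-[3-methoxy-4-(triisopropylsilyloxy)phenyl]butane-1,4-diol (C1 and C4 epimer mixture) | COc1cc(ccc1O[Si](C(C)C)(C(C)C)C(C)C)C(O)[C@H](CO)[C@@H](CO)C(O)c1ccc(OCC=C)c(OC)c1
F4 | step 5 | methyl (E)-3-[3-methoxy-4-(triisopropylsilyloxy)phenyl]prop-2-enoate | COc1cc(/C=C/C(=O)OC)ccc1O[Si](C(C)C)(C(C)C)C(C)C
F5 | step 5 | rac-dimethyl (1S,2S,3R,4R)-3,4-bis[3-methoxy-4-(triisopropylsilyloxy)phenyl]cyclobutane-1,2-dicarboxylate (all-trans; racemate, one enantiomer drawn) | COc1cc(ccc1O[Si](C(C)C)(C(C)C)C(C)C)[C@@H]1[C@@H](c2ccc(O[Si](C(C)C)(C(C)C)C(C)C)c(OC)c2)[C@H](C(=O)OC)[C@H]1C(=O)OC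
F6 | step 5 | {(1S,2S,3R,4R)-3,4-bis[3-methoxy-4-(triisopropylsilyloxy)phenyl]cyclobutane-1,2-diyl}dimethanol | COc1cc(ccc1O[Si](C(C)C)(C(C)C)C(C)C)[C@@H]1[C@@H](c2ccc(O[Si](C(C)C)(C(C)C)C(C)C)c(OC)c2)[C@H](CO)[C@H]1CO
F7 | step 5 | (1R,3aS,4R,6aS)-1,4-bis[3-methoxy-4-(triisopropylsilyloxy)phenyl]tetrahydro-1H,3H-furo[3,4-c]furan | COc1cc([C@@H]2OC[C@@H]3[C@H]2CO[C@H]3c2ccc(O[Si](C(C)C)(C(C)C)C(C)C)c(OC)c2)ccc1O[Si](C(C)C)(C(C)C)C(C)C
F8 | step 5 | (−)-pinoresinol, 4,4'-[(1R,3aS,4R,6aS)-tetrahydro-1H,3H-furo[3,4-c]furan-1,4-diyl]bis(2-methoxyphenol) | COc1cc([C@@H]2OC[C@@H]3[C@H]2CO[C@H]3c2ccc(O)c(OC)c2)ccc1O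
F9 | step 3 | [trans-5-({[tert-butyl(dimethyl)silyl]oxy}methyl)-2,2-dimethyl-1,3-dioxolan-4-yl]methanol | CC1(C)OC(CO)C(CO[Si](C)(C)C(C)(C)C)O1
F10 | step 3 | [trans-5-({[tert-butyl(dimethyl)silyl]oxy}methyl)-2,2-dimethyl-1,3-dioxolan-4-yl]methyl (E)-3-[4-(allyloxy)-3-methoxyphenyl]prop-2-enoate | COc1cc(/C=C/C(=O)OCC2OC(C)(C)OC2CO[Si](C)(C)C(C)(C)C)ccc1OCC=C
F11 | step 3 | [trans-5-(hydroxymethyl)-2,2-dimethyl-1,3-dioxolan-4-yl]methyl (E)-3-[4-(allyloxy)-3-methoxyphenyl]prop-2-enoate | COc1cc(/C=C/C(=O)OCC2OC(C)(C)OC2CO)ccc1OCC=C
F0 | step 9 | none | none
A1 | alternative 1 | methyl 6-[3-methoxy-4-(triisopropylsilyloxy)phenyl]-2-[3-methoxy-4-(pivaloyloxy)phenyl]-3-oxabicyclo[3.1.0]hexane-1-carboxylate (configuration as in the SMILES) | COC(=O)[C@@]12[C@@H](c3ccc(O[Si](C(C)C)(C(C)C)C(C)C)c(OC)c3)[C@@H]1CO[C@H]2c1ccc(OC(=O)C(C)(C)C)c(OC)c1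
A2 | alternative 2 | 3,4-trans 3-[hydroxy{3-methoxy-4-[(3-methylbut-2-en-1-yl)oxy]phenyl}methyl]-4-{2-[3-methoxy-4-(triisopropylsilyloxy)phenyl]-1,3-dithian-2-yl}-5-(menthyloxy)dihydrofuran-2(3H)-one (configuration as in the SMILES) | O=C1[C@@H]([C@@H](O)c2ccc(OCC=C(C)C)c(OC)c2)[C@H](C2(SCCCS2)c2ccc(O[Si](C(C)C)(C(C)C)C(C)C)c(OC)c2)[C@@H](O[C@H]2C[C@@H](C)CC[C@@H]2C(C)C)O1
A3 | alternative 3 | methyl 4-({[tert-butyl(dimethyl)silyl]oxy}methyl)-5-[3-methoxy-4-(triisopropylsilyloxy)phenyl]tetrahydrofuran-3-carboxylate (configuration as in the SMILES) | COc1cc(ccc1O[Si](C(C)C)(C(C)C)C(C)C)[C@@H]1OC[C@@H](C(=O)OC)[C@H]1CO[Si](C)(C)C(C)(C)C
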